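**Assumption:** the SMILES contains no stereocentre and no stereodefined double bond, so the target is achiral and no enantiocontrol is needed.

## Retrosynthetic overview
1. Target ⇒ two aryl C–O bonds made last, by O-insertion into the two aryl C–B bonds of a non-phenolic benzhydrol bis(boronate), para to the carbinol carbon.
2. The new para-phenoxides then expel the benzhydryl oxygen as a p-quinone methide, and hydride turns that carbon into the CH2 bridge.
3. Bis(boronate) ⇒ sterically governed Ir-catalysed C–H borylation of the benzhydrol. Benzhydrol ⇒ two sp2–sp3 C–C bonds by B-alkyl Suzuki coupling of bis(2-bromo-6-methoxyphenyl)methanol with hydroborated 4-vinylguaiacol.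
4. Dibromobenzhydrol ⇒ two molecules of C2-lithiated 3-bromoanisole plus ethyl formate as the one-carbon linchpin.
5. No ring is formed, because all four benzene rings are bought.

## Route

Step 1
Reactants: 1 3-bromoanisole (2.1 equiv); 2 ethyl formate (1.0 equiv)
Product: 5 bis(2-bromo-6-methoxyphenyl)methanol, via (2-bromo-6-methoxyphenyl)lithium 3 (not isolated), via 2-bromo-6-methoxybenzaldehyde 4 (not isolated)
Conditions: LDA (commercial solution, 2.1 equiv), THF, −78 °C, 1 h; HCO2Et, −78 °C, 2 h; 1 M HCl quench at −78 °C → rt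
Reagents that add atoms: none
Why: Br and OMe together acidify only C2–H, so directed ortho-metalation occurs there (−78 °C prevents LiBr loss to the aryne), and two ArLi add to the formate through aldehyde 4 (double 1,2-addition); the carbinol carbon carries two identical aryl groups and is not a stereocentre.

Step 2
Reactants: 5 bis(2-bromo-6-methoxyphenyl)methanol; 6 2-methoxy-4-vinylphenol (4-vinylguaiacol, 2.4 equiv)
Product: 8 bis{2-[2-(4-hydroxy-3-methoxyphenyl)ethyl]-6-methoxyphenyl}methanol, via 9-{2-[4-(9-borabicyclo[3.3.1]nonan-9-yloxy)-3-methoxyphenyl]ethyl}-9-borabicyclo[3.3.1]nonane 7 (not isolated)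
Conditions: 6, 9-BBN-H (5.0 equiv), THF, 0 °C → rt; then 5, PdCl2(dppf) (6 mol %), 3 M aq NaOH, THF, 65 °C; aq NH4Cl work-up
Reagents that add atoms: none
Why: The first 9-BBN masks the phenol as a borinate and the second adds anti-Markovnikov (Brown hydroboration); in the B-alkyl Suzuki–Miyaura coupling the wide-bite dppf ligand favours reductive elimination over β-hydride elimination, free 2-bromobenzhydrols are tolerated, and the saturated product cannot undergo the 6-exo carbopalladation that a stepwise Heck route would risk.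

Step 3
Reactants: 8 bis{2-[2-(4-hydroxy-3-methoxyphenyl)ethyl]-6-methoxyphenyl}methanol
Product: 9 C4,C4'-bis(Bpin)-O,O',O''-tris(Bpin) benzhydrol (crude residue kept under N2)
Conditions: [Ir(cod)OMe]2 (2.5 mol %), dtbpy (5 mol %), HBpin (6.5 equiv), THF, rt → 70 °C, N2; THF and excess HBpin removed in vacuo
Reagents that add atoms: pinacolborane, CC1(C)OBOC1(C)C
Why: HBpin first turns both guaiacol OH groups and the carbinol OH into O-Bpin with loss of H2, and the (dtbpy)Ir tris(boryl) catalyst then borylates the only C–H bonds without an ortho neighbour, C4 of each 1,2,3-trisubstituted inner ring (para to the carbinol carbon), because every outer-ring C–H is ortho to a substituent (sterically governed Ir-catalysed aromatic C–H borylation); no stereocentre is created.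

Step 4
Reactants: 9 C4,C4'-bis(Bpin)-O,O',O''-tris(Bpin) benzhydrol (crude residue of Step 3)
Product: 13 4,4'-methylenebis{5-[2-(4-hydroxy-3-methoxyphenyl)ethyl]-3-methoxyphenol} (target), via pentakis(O-Bpin) borate ester 10 (not isolated), via bis{4-hydroxy-2-[2-(4-hydroxy-3-methoxyphenyl)ethyl]-6-methoxyphenyl}methanol 11 (not isolated), via p-quinomethide 4-(arylmethylidene)cyclohexa-2,5-dien-1-one 12 (not isolated)
Conditions: anhydrous Me3NO (2.6 equiv), THF, 50 °C; then NaBH4 (6 equiv), 2 M aq NaOH, 65 °C, N2; then 1 M HCl to pH 5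
Reagents that add atoms: trimethylamine N-oxide, C[N+](C)(C)[O-]
Why: Proposed new method: boronate-oxidation-triggered self-immolative deoxygenation of a non-phenolic benzhydrol – anhydrous Me3NO forms the two aryl C–O bonds by B-ate formation and 1,2-aryl shift, giving 10 in which all five oxygens are still masked as O-Bpin and no nucleophilic peroxide is present that could cleave the later quinone methide; aqueous NaOH then frees tetraphenol 11 with borohydride already in the flask, its para-phenoxide expels the benzhydryl hydroxide (1,6-elimination) to give p-quinone methide 12 (11 minus water: one inner ring is a cyclohexa-2,5-dien-1-one joined to the former carbinol CH by an exocyclic C=C whose geometry is immaterial), whose four flanking ortho substituents let only hydride reach the exocyclic carbon (1,6-addition), and the basic medium avoids the benzhydryl cation that would close onto an outer ring to a dibenzosuberane; the closest known reaction types are the N-oxide oxidation of arylboronates to phenols, the oxidation-triggered 1,6-elimination of 4-boronobenzyl self-immolative linkers, and the NaBH4/NaOH hydrogenolysis of 4-hydroxybenzyl alcohols, which have not been merged into a deoxygenation or applied to a benzhydrol; no stereocentre is created.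

## Compound list
1 | 3-bromoanisole | COc1cccc(Br)c1 | starting material
2 | ethyl formate | CCOC=O | starting material
3 | (2-bromo-6-methoxyphenyl)lithium | [Li]c1c(Br)cccc1OC | intermediate
4 | 2-bromo-6-methoxybenzaldehyde | COc1cccc(Br)c1C=O | intermediate
5 | bis(2-bromo-6-methoxyphenyl)methanol | COc1cccc(Br)c1C(O)c1c(Br)cccc1OC | intermediate
6 | 2-methoxy-4-vinylphenol | COc1cc(C=C)ccc1O | starting material
7 | 9-{2-[4-(9-BBN-9-yloxy)-3-methoxyphenyl]ethyl}-9-BBN | COc1cc(CCB2C3CCCC2CCC3)ccc1OB1C2CCCC1CCC2 | intermediate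
8 | bis{2-[2-(4-hydroxy-3-methoxyphenyl)ethyl]-6-methoxyphenyl}methanol | COc1cc(CCc2cccc(OC)c2C(O)c2c(CCc3ccc(O)c(OC)c3)cccc2OC)ccc1O | intermediate
9 | C4,C4'-bis(Bpin)-O,O',O''-tris(Bpin) benzhydrol | COc1cc(CCc2cc(B3OC(C)(C)C(C)(C)O3)cc(OC)c2C(OB2OC(C)(C)C(C)(C)O2)c2c(CCc3ccc(OB4OC(C)(C)C(C)(C)O4)c(OC)c3)cc(B3OC(C)(C)C(C)(C)O3)cc2OC)ccc1OB1OC(C)(C)C(C)(C)O1 | intermediate
10 | pentakis(O-Bpin) borate ester | COc1cc(CCc2cc(OB3OC(C)(C)C(C)(C)O3)cc(OC)c2C(OB2OC(C)(C)C(C)(C)O2)c2c(CCc3ccc(OB4OC(C)(C)C(C)(C)O4)c(OC)c3)cc(OB3OC(C)(C)C(C)(C)O3)cc2OC)ccc1OB1OC(C)(C)C(C)(C)O1 | intermediate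
11 | bis{4-hydroxy-2-[2-(4-hydroxy-3-methoxyphenyl)ethyl]-6-methoxyphenyl}methanol | COc1cc(CCc2cc(O)cc(OC)c2C(O)c2c(CCc3ccc(O)c(OC)c3)cc(O)cc2OC)ccc1O | intermediate
12 | p-quinomethide 4-(arylmethylidene)cyclohexa-2,5-dien-1-one | COC1=CC(=O)C=C(CCc2ccc(O)c(OC)c2)C1=Cc1c(CCc2ccc(O)c(OC)c2)cc(O)cc1OC | intermediate
13 | 4,4'-methylenebis{5-[2-(4-hydroxy-3-methoxyphenyl)ethyl]-3-methoxyphenol} | COc1cc(CCc2cc(O)cc(OC)c2Cc2c(CCc3ccc(O)c(OC)c3)cc(O)cc2OC)ccc1O | target

## Totals
Total step count: 4. Steps 3 and 4 are telescoped, and 9 is only freed of volatiles. Longest linear sequence: 4 (1 → 5 → 8 → 9 → 13).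

## Steps most likely to fail

**Step 4 (proposed new step).**
- Risks:
  - Hydroxide loss from 11 may be slow.
  - In strong base 12 exists as a delocalised phenoxide of lowered electrophilicity.
  - Phenoxides may capture 12 instead of hydride.
  - Minor regioisomeric boronates from Step 3 cannot be removed from crude 9.
- The fallback uses known chemistry only. It sets out from 5 and returns at 13.
- The carbinol oxygen is removed before any nucleophilic side chain is present. Et3SiH/TFA in CH2Cl2 at 0 °C (ionic hydrogenation) gives bis(2-bromo-6-methoxyphenyl)methane F1.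
- The B-alkyl Suzuki coupling of Step 2 with borane 7 then gives bis{2-[2-(4-hydroxy-3-methoxyphenyl)ethyl]-6-methoxyphenyl}methane F2.
- Standard Ir/dtbpy/HBpin borylation with aqueous work-up and chromatography gives the isolated 4,4'-bis(pinacolboronate) F3.
- NaBO3·4H2O in THF–water at rt oxidises F3 to 13. No quinone methide is involved.

**Step 2.**
- Risks: β-hydride elimination or hydrodebromination at the hindered bromides, and a heavy boron load from the unprotected phenol.
- The fallback sets out from 5 and 6 and returns at 8. It replaces the sp2–sp3 coupling with an sp2–sp2 coupling followed by reduction.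
- Cross-metathesis of 6 with vinyl-Bpin (Grubbs II, CH2Cl2, 40 °C) gives (E)-2-methoxy-4-[2-(pinacolboryl)vinyl]phenol F4.
- Twofold Suzuki coupling with 5 gives bis{2-[(E)-2-(4-hydroxy-3-methoxyphenyl)ethenyl]-6-methoxyphenyl}methanol F5. Conditions are Pd(OAc)2/SPhos, K3PO4, THF–water, 60 °C, with excess F4 to outrun intramolecular carbopalladation.
- Neutral hydrogenation (H2, Pd/C, EtOAc) saturates both alkenes, leaves the benzhydrol intact, and gives 8.

**Step 1.**
- Risk: the second addition (hindered ArLi to hindered aldehyde 4) may be too slow at −78 °C, and 3 decomposes to the aryne on warming.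
- The fallback sets out from 1 and returns at 5.
- The lithio species 3 is trapped at once with I2 to give 1-bromo-2-iodo-3-methoxybenzene F6.
- Selective I/Mg exchange with iPrMgCl·LiCl (THF, −20 °C) gives (2-bromo-6-methoxyphenyl)magnesium chloride F7. This reagent tolerates −20 °C to 0 °C.
- F7 is added twice to ethyl formate 2 over several hours to give 5.

## Further compounds
F1 | step 4 | bis(2-bromo-6-methoxyphenyl)methane | COc1cccc(Br)c1Cc1c(Br)cccc1OC
F2 | step 4 | bis{2-[2-(4-hydroxy-3-methoxyphenyl)ethyl]-6-methoxyphenyl}methane | COc1cc(CCc2cccc(OC)c2Cc2c(CCc3ccc(O)c(OC)c3)cccc2OC)ccc1O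
F3 | step 4 | bis{2-[2-(4-hydroxy-3-methoxyphenyl)ethyl]-6-methoxy-4-(pinacolboryl)phenyl}methane | COc1cc(CCc2cc(B3OC(C)(C)C(C)(C)O3)cc(OC)c2Cc2c(CCc3ccc(O)c(OC)c3)cc(B3OC(C)(C)C(C)(C)O3)cc2OC)ccc1O
F4 | step 2 | (E)-2-methoxy-4-[2-(pinacolboryl)vinyl]phenol | COc1cc(/C=C/B2OC(C)(C)C(C)(C)O2)ccc1O
F5 | step 2 | bis{2-[(E)-2-(4-hydroxy-3-methoxyphenyl)ethenyl]-6-methoxyphenyl}methanol | COc1cc(/C=C/c2cccc(OC)c2C(O)c2c(/C=C/c3ccc(O)c(OC)c3)cccc2OC)ccc1O
F6 | step 1 | 1-bromo-2-iodo-3-methoxybenzene | COc1cccc(Br)c1I
F7 | step 1 | (2-bromo-6-methoxyphenyl)magnesium chloride | COc1cccc(Br)c1[Mg]Cl
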